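The ratio I start from is winter's target over noon's at 0.40 h: 2.97, between two flasks with the same substrate, one holding twice the partner of the other.

| flask | substrate | partner | time |
|---|---|---|---|
| noon | 0.250 M | 0.200 M |  |
| dawn | 0.500 M | 0.200 M |  |
| winter | 0.250 M | 0.400 M |  |
| midnight | 0.250 M | 0.200 M | 11 h |

| noon run: time / h | noon run: [target] / M | dawn run: time / h | dawn run: [target] / M | winter run: time / h | winter run: [target] / M |
|---|---|---|---|---|---|
| 0.21 | 0.0113 | 0.21 | 0.0138 | 0.21 | 0.0279 |
| 0.40 | 0.0156 | 0.40 | 0.0311 | 0.40 | 0.0464 |
| 0.77 | 0.0266 | 0.77 | 0.0535 | 0.77 | 0.0762 |
| 1.5 | 0.0459 | 1.5 | 0.0873 | 1.5 | 0.1164 |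
| 2.8 | 0.0716 | 2.8 | 0.1212 | 2.8 | 0.1426 |
| 5.3 | 0.0944 | 5.3 | 0.1473 | 5.3 | 0.1480 |

(each reading ± 0.002 M)

1. how the opening rate goes with [substrate] round the charge of the noon run: the exponent of the rate at two percent of substrate gone to target (one fixed amount of target, the same in the runs compared)
2. how the opening rate goes with [partner] round the charge of the noon run: the exponent of the rate at two percent of substrate gone to target
3. target in the midnight run at 11 h, as a share of the substrate charged

- Overall: substrate + partner -> target.
- Constant volume, constant temperature.
- "The second partner" is partner.
- An order is taken over about fifteen percent of the charge, up and down.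

I go to logarithms. One doubling is 0.301 in powers of ten, so I divide the logarithm of a ratio of rates by that figure to get a doubling exponent, which is an apparent order taken across the doubling. The ratio can be read in two ways, and they bracket the exponent for partner.

Each flask's mean rate sags as target builds: winter's falls from 0.116 M h⁻¹ over the first 0.40 h to 0.0776 M h⁻¹ over the first 1.5 h. At equal time winter is further along that sag, holding more target than noon, so the ratio above reads low and gives a floor of 1.57.

At equal target, near 0.0459 M, noon needs 1.5 h and winter 0.40 h. By the overall equation noon has by then spent 22.9% of its partner and winter 11.6%, so this ratio of times reads high and gives a ceiling of 1.91.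

By hand I get no closer than the middle, 1.74, my doubling exponent for partner. One reading's scatter moves the floor by 0.174.

The forecast gives 0.95 for substrate, 46% for midnight at 11 h, and 1.5 for partner (“the local order at noon is perhaps 1.5”), which lies just under my floor, by less than that scatter.

The flask gives 1.7 for partner, an order taken round noon's charge, which stands inside my bracket for the doubling, with 1.0 for substrate and 45.5% for midnight.

    substrate + partner → target (0.2257 L mol⁻¹ h⁻¹)
    substrate + 2 partner → target + partner (2.794 L² mol⁻² h⁻¹)
    substrate + partner + target → 2 target (5.544 L² mol⁻² h⁻¹)
    target + partner → side product (0.4536 L mol⁻¹ h⁻¹)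

At the fixed early amount of target, winter's rate is 3.5 times noon's, where my exponent gives 3.34. Dawn, with twice the substrate of noon, runs at 2.0 times noon's rate at that amount, and the logarithm of that ratio over 0.301 gives a doubling exponent of 1.02.

The earlier runs and the new flask were computed with made-up constants; scatter was added.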